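Start at the late end of both earlier runs and count what is left: at 4.00 min Wednesday's reading leaves 93.8% of its charge as something other than target, and Friday's reading leaves 99.6%.

| setting | Wednesday's | Friday's | red | amber | teal | ochre |
|---|---|---|---|---|---|---|
| solid substrate | 6.7 mM | 39 mM | 6.0 mM | 10 mM | 15 mM | 25 mM |
| precatalyst | 0.24 µM | 0.24 µM | 0.24 µM | 0.24 µM | 0.24 µM | 0.24 µM |
| remark | run made earlier | run made earlier |  |  |  |  |
| time |  |  | 4.0 min | 4.0 min | 4.0 min | 4.0 min |

| run | time / min | target / % |
|---|---|---|
| Wednesday's | 0.333 | 0.5 |
| Wednesday's | 1.00 | 0 |
| Wednesday's | 2.00 | 1.4 |
| Wednesday's | 3.00 | 3.0 |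
| Wednesday's | 4.00 | 6.2 |
| Friday's | 0.833 | 1.2 |
| Friday's | 1.50 | 0.7 |
| Friday's | 2.50 | 0.9 |
| Friday's | 3.00 | 1.7 |
| Friday's | 4.00 | 0.4 |

(standard deviation of a reading: 0.5 percentage points)

- solid substrate is a solid; its amount is given per volume of the solution
- the analysis behind the earlier runs scatters by 0.5 percentage points, standard deviation
- at the start none of the solid substrate is in solution
- "hardly changes" means that all values lie within two and a half points (for a concentration: within two and a half percent of the largest)

1. [target] at the end for red, amber, teal, ochre, in this order
2. the shape of the row from first to last (rises all the way / falls all the way / falls, then rises / hardly changes / rises, then falls)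

Multiply the fraction made by the charge and call the product the take: Wednesday's reads 0.415 mM, and Friday's reads 0.156 mM, although Friday's charge is 5.82 times Wednesday's.

Now bound the take from above. Red's fraction left cannot fall below zero, so its take cannot pass its charge of 6.0 mM. To go further, suppose the flask is zero order in the charge, so that the pace ignores how much solid lies there; then one take serves every flask, and the earlier runs can speak for red. On that supposition, Friday's reading plus two standard deviations gives an estimated upper limit of 0.546 mM, and Wednesday's reading plus two gives 0.482 mM. Then estimate a lower limit: Friday's reading minus two standard deviations falls under zero and gives nothing, while Wednesday's gives 0.348 mM.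

The top of the window from 0.348 mM to 0.482 mM leaves 92.0% of red's charge and 98.1% of ochre's as something other than target. Commit to Wednesday's take for all four flasks, which is 6.92% of red's charge and 1.66% of ochre's, so the row hardly changes.

The forecast gives 0.36 mM, 0.5 mM, 0.5 mM and 0.42 mM, shape rises, then falls, on the ground that “much dissolved substrate inhibits or stalls the catalyst”; this differs from the reckoning above, with red and ochre inside the window and amber and teal above it.

The flasks give 0.417 mM, 0.417 mM, 0.417 mM and 0.417 mM: the row hardly changes.

    precatalyst ⇌ enzyme (K = 26.0, k = 0.129 min⁻¹)
    starting material + target → side product (k = 5.04 M⁻¹ min⁻¹)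
    solid substrate ⇌ starting material, rate k3*(cs3 - [starting material]) while solid is left; crystals form when [starting material] > cs3 (solubility = 7.10 mM, k = 0.0890 min⁻¹)
    starting material + enzyme → target + enzyme, rate k4*[starting material]*[enzyme]/(1 + ([starting material]/Km4)) (10.7 mM, k = 29500 M⁻¹ s⁻¹)

At 4.00 min red still holds 63.9% of its charge as solid substrate. Wednesday's take divided by red's charge is 6.92%, and at that time red holds 6.94% as target. Divided by ochre's charge, Wednesday's take is 1.66%, and at 4.00 min ochre holds 1.67% as target.

Readings and results are calculated with constants of no real substance; noise was put on by code.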